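**Plan**
- Retrosynthetic cuts, in order: the seven O–benzyl bonds of a protected core; the two outer aryl–butanoyl bonds and the central aryl–acyl bond; in each outer ring, the bond from the bridge-bearing carbon to the C–OH carbon beside the C-methyl carbon; finally the two tether C–C bonds (as styryl C=C), back to a phloroglucinol dialdehyde and a 6-methyl-2-pyranone.
- Enabling feature: each outer ring is a C-methylphloroglucinol monomethyl ether whose OMe carbon is para to the bridge-bearing carbon and next to the C-methyl carbon. That is the C4(OMe)/C3(Me) unit of a 4-methoxy-3-methyl-2-pyranone after the first side-chain carbon on C6 has bonded to the lactone carbon C2.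
- Forward order: the central ring is present from the start (phloroglucinol, then dialdehyde, bromide at the last ring CH, tribenzyl ether). Two pyranones are attached by condensation and the alkenes saturated. Both outer benzene rings then close in one operation. The central acyl group enters by Br/Li exchange, the outer butanoyl groups by Friedel–Crafts acylation, and hydrogenolysis ends the route.
- Stereochemistry: the one stereocentre, (S), comes unchanged from (S)-2-methylbutanoic acid and is introduced only after the hot methoxide step.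

Key step: step 9

Assumption: the ring transformation established for 4-methoxy-6-methyl-2-pyranone is taken to extend to 6-(2-arylethyl)-3-methyl congeners, and aryl benzyl ethers and an aryl bromide without ortho hydrogen are taken to survive NaOMe in methanol at 185 °C.

**Route**

Step 1
Reactants: 1 phloroglucinol (benzene-1,3,5-triol)
Product: 3 2,4,6-trihydroxybenzene-1,3-dicarbaldehyde, via bis(iminium) dichloride 2 (not isolated)
Conditions: POCl3 (2.2 equiv), DMF, EtOAc, 0 °C to rt; then H2O, 50 °C
Reagents that add atoms: N,N-dimethylformamide, CN(C)C=O; water, O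
Why: Vilsmeier–Haack formylation, in which the chloroiminium ion attacks the strongly activated ring twice and a third attack is held back by the two electron-withdrawing iminium groups and the limited amount of reagent.

Step 2
Reactants: 3 2,4,6-trihydroxybenzene-1,3-dicarbaldehyde
Product: 4 5-bromo-2,4,6-trihydroxybenzene-1,3-dicarbaldehyde
Conditions: NBS (1.0 equiv), MeCN, 0 °C
Reagents that add atoms: N-bromosuccinimide, O=C1CCC(=O)N1Br
Why: Electrophilic aromatic bromination goes to the only unsubstituted ring carbon, which is ortho or para to all three hydroxyls, and the bromide then blocks this carbon against C-benzylation and acylation and later serves as the handle for the central acyl group.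

Step 3
Reactants: 4 5-bromo-2,4,6-trihydroxybenzene-1,3-dicarbaldehyde
Product: 5 2,4,6-tris(benzyloxy)-5-bromobenzene-1,3-dicarbaldehyde
Conditions: BnBr, K2CO3, DMF, 60 °C
Reagents that add atoms: benzyl bromide, BrCc1ccccc1
Why: Williamson ether synthesis, in which the phenoxides can react only at oxygen because no ring carbon is free, and warm DMF with K2CO3 is enough to alkylate the chelated ortho-formyl phenols.

Step 4
Reactants: 6 4-hydroxy-6-methyl-2H-pyran-2-one
Product: 7 4-hydroxy-6-methyl-3-[(phenylsulfanyl)methyl]-2H-pyran-2-one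
Conditions: (CH2O)n, PhSH, piperidine (cat.), AcOH (cat.), EtOH, reflux
Reagents that add atoms: formaldehyde (as paraformaldehyde), C=O; thiophenol, Sc1ccccc1
Why: Knoevenagel condensation of formaldehyde at the nucleophilic C3 followed by thia-Michael trapping of the 3-methylene intermediate by thiophenol (a Mannich-type phenylthiomethylation) puts one carbon on C3 and suppresses the usual methylene-bridged dimer.

Step 5
Reactants: 7 4-hydroxy-6-methyl-3-[(phenylsulfanyl)methyl]-2H-pyran-2-one
Product: 8 4-hydroxy-3,6-dimethyl-2H-pyran-2-one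
Conditions: Raney Ni, EtOH, reflux
Reagents that add atoms: none
Why: Raney Ni desulfurization cleaves both C–S bonds by hydrogenolysis and leaves the C3 methyl group, while the electron-rich, fully conjugated pyranone double bonds are not reduced under these conditions.

Step 6
Reactants: 8 4-hydroxy-3,6-dimethyl-2H-pyran-2-one
Product: 9 4-methoxy-3,6-dimethyl-2H-pyran-2-one
Conditions: Me2SO4, K2CO3, acetone, reflux
Reagents that add atoms: dimethyl sulfate, COS(=O)(=O)OC
Why: Williamson-type O-methylation of the vinylogous acid with K2CO3 and Me2SO4 in acetone is known to favour the 4-methoxy-2-pyranone over the isomeric 2-methoxy-4-pyranone.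

Step 7
Reactants: 5 2,4,6-tris(benzyloxy)-5-bromobenzene-1,3-dicarbaldehyde; 9 4-methoxy-3,6-dimethyl-2H-pyran-2-one (2.5 equiv)
Product: 10 6,6'-[[2,4,6-tris(benzyloxy)-5-bromo-1,3-phenylene]di[(E)-ethene-2,1-diyl]]bis(4-methoxy-3-methyl-2H-pyran-2-one)
Conditions: Mg(OMe)2, MeOH, reflux; then AcOH
Reagents that add atoms: none
Why: Vinylogous aldol condensation, in which Mg(OMe)2 deprotonates the C6 methyl group of the 4-methoxy-2-pyranone (C3 is blocked by its methyl), the carbanion adds to each aldehyde and loss of water gives the conjugated (E)-styrylpyranones, as in classical styrylpyranone syntheses.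

Step 8
Reactants: 10 6,6'-[[2,4,6-tris(benzyloxy)-5-bromo-1,3-phenylene]di[(E)-ethene-2,1-diyl]]bis(4-methoxy-3-methyl-2H-pyran-2-one)
Product: 11 6,6'-[[2,4,6-tris(benzyloxy)-5-bromo-1,3-phenylene]di(ethane-2,1-diyl)]bis(4-methoxy-3-methyl-2H-pyran-2-one)
Conditions: TsNHNH2, NaOAc, DME/H2O, reflux
Reagents that add atoms: none
Why: Diimide reduction transfers H2 in a concerted syn fashion to the 1,2-disubstituted styryl C=C much faster than to the tri- and tetrasubstituted, donor-substituted ring double bonds, and it leaves benzyl ethers and the aryl bromide untouched where catalytic hydrogenation would not.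

Step 9
Reactants: 11 6,6'-[[2,4,6-tris(benzyloxy)-5-bromo-1,3-phenylene]di(ethane-2,1-diyl)]bis(4-methoxy-3-methyl-2H-pyran-2-one)
Product: 13 2,2'-[[2,4,6-tris(benzyloxy)-5-bromo-1,3-phenylene]bis(methylene)]bis(5-methoxy-4-methylbenzene-1,3-diol), via ring-opened bis(keto ester) 12 (not isolated)
Conditions: NaOMe (excess), MeOH, 185 °C (sealed vessel); then aq. HCl
Reagents that add atoms: none
Why: Methoxide adds to each lactone carbonyl and opens the pyranone to the methyl (E)-3-methoxy-2-methyl-5-oxohept-2-enoate 12, in which the ester and the ketone branch are held cis on the tetrasubstituted double bond; the ketone enolate at the former side-chain CH2 (C6 of the heptenoate) then attacks the ester carbonyl in an intramolecular Claisen (Dieckmann-type) condensation, and loss of methoxide followed by enolization gives the resorcinol. The closest known reaction is the NaOMe-mediated conversion of 4-methoxy-6-methyl-2-pyranone into 5-methoxyresorcinol, applied here to a 6-alkyl homologue on both arms of one molecule. Each of the two benzene rings closes by a 6-(enolexo)-exo-trig attack of carbon on the ester carbonyl, forming the bond between the bridge-bearing carbon and the C–OH carbon next to the C-methyl carbon. No stereocentre is formed. The step needs closure from the side-chain carbon and not from the more acidic C4 methylene between ketone and enol ether, and ring size secures this, since the C4 enolate could only form a four-membered ring and therefore merely equilibrates; the O-methyl position is fixed because the vinylogous ester oxygen stays on its carbon and alkoxide exchange with the solvent is degenerate. The benzyl ethers and the aryl bromide, which sits on an electron-rich ring and has no ortho hydrogen for aryne formation, should be inert to methoxide.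

Step 10
Reactants: 13 2,2'-[[2,4,6-tris(benzyloxy)-5-bromo-1,3-phenylene]bis(methylene)]bis(5-methoxy-4-methylbenzene-1,3-diol)
Product: 14 1,3,5-tris(benzyloxy)-2,4-bis[[2,6-bis(benzyloxy)-4-methoxy-3-methylphenyl]methyl]-6-bromobenzene
Conditions: BnBr, K2CO3, DMF, 60 °C
Reagents that add atoms: benzyl bromide, BrCc1ccccc1
Why: Williamson O-benzylation of the four outer phenols in DMF, where O-alkylation dominates over C-alkylation, masks all acidic protons before the organolithium and acylation steps.

Step 11
Reactants: 15 (S)-2-methylbutanoic acid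
Product: 17 (2S)-N-methoxy-N,2-dimethylbutanamide, via acyl imidazole 16 (not isolated)
Conditions: CDI, CH2Cl2, 0 °C to rt; then MeNHOMe·HCl, rt
Reagents that add atoms: N,O-dimethylhydroxylamine hydrochloride, CNOC.Cl
Why: Amide formation through the acyl imidazole proceeds without any base able to enolize the activated acid, so the (S) centre is carried over unchanged into the Weinreb amide.

Step 12
Reactants: 14 1,3,5-tris(benzyloxy)-2,4-bis[[2,6-bis(benzyloxy)-4-methoxy-3-methylphenyl]methyl]-6-bromobenzene; 17 (2S)-N-methoxy-N,2-dimethylbutanamide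
Product: 20 (2S)-1-[2,4,6-tris(benzyloxy)-3,5-bis[[2,6-bis(benzyloxy)-4-methoxy-3-methylphenyl]methyl]phenyl]-2-methylbutan-1-one, via aryllithium 18 (not isolated), via lithium hemiaminal adduct 19 (not isolated)
Conditions: n-BuLi, THF, −78 °C; then 17, −78 to −20 °C; then aq. HCl (1 M), 0 °C
Reagents that add atoms: none
Why: Bromine–lithium exchange at −78 °C followed by Weinreb ketone synthesis, in which the aryllithium adds once to the amide and the chelated tetrahedral adduct collapses to the ketone only on quench, so over-addition and enolization of the product are avoided and the (S) centre of 17 is retained.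

Step 13
Reactants: 20 (2S)-1-[2,4,6-tris(benzyloxy)-3,5-bis[[2,6-bis(benzyloxy)-4-methoxy-3-methylphenyl]methyl]phenyl]-2-methylbutan-1-one; 21 butanoic anhydride
Product: 22 (2S)-1-[2,4,6-tris(benzyloxy)-3,5-bis[[2,6-bis(benzyloxy)-3-butanoyl-4-methoxy-5-methylphenyl]methyl]phenyl]-2-methylbutan-1-one
Conditions: 21 (1.2 equiv), (CF3CO)2O (3 equiv), CH2Cl2, 0 °C to rt
Reagents that add atoms: none
Why: Friedel–Crafts acylation in which butanoic anhydride and (CF3CO)2O exchange to two molecules of butanoic trifluoroacetic anhydride, so that one molecule of 21 delivers both butanoyl groups, which can enter only at the two outer-ring CH positions flanked by OBn and OMe, the sole unsubstituted carbons of the three oxygenated rings, while the absence of a metal Lewis acid and the low temperature spare the benzyl ethers and limit enolization of the α-branched ketone.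

Step 14
Reactants: 22 (2S)-1-[2,4,6-tris(benzyloxy)-3,5-bis[[2,6-bis(benzyloxy)-3-butanoyl-4-methoxy-5-methylphenyl]methyl]phenyl]-2-methylbutan-1-one
Product: 23 agrimol B, (2S)-1-[3,5-bis[(3-butanoyl-2,6-dihydroxy-4-methoxy-5-methylphenyl)methyl]-2,4,6-trihydroxyphenyl]-2-methylbutan-1-one
Conditions: H2 (1 atm), Pd/C, EtOAc/MeOH, rt
Reagents that add atoms: none
Why: Hydrogenolysis of the seven benzyl ethers over Pd/C is neutral, does not reduce the ortho-oxygenated aryl ketones and cannot epimerize the α stereocentre.

**Compound list**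

1 | phloroglucinol (benzene-1,3,5-triol) | Oc1cc(O)cc(O)c1 | starting material
2 | N,N'-[(2,4,6-trihydroxy-1,3-phenylene)dimethylidyne]bis(N-methylmethanaminium) dichloride | C[N+](C)=Cc1c(O)cc(O)c(C=[N+](C)C)c1O.[Cl-].[Cl-] | intermediate
3 | 2,4,6-trihydroxybenzene-1,3-dicarbaldehyde | O=Cc1c(O)cc(O)c(C=O)c1O | intermediate
4 | 5-bromo-2,4,6-trihydroxybenzene-1,3-dicarbaldehyde | O=Cc1c(O)c(Br)c(O)c(C=O)c1O | intermediate
5 | 2,4,6-tris(benzyloxy)-5-bromobenzene-1,3-dicarbaldehyde | O=Cc1c(OCc2ccccc2)c(Br)c(OCc2ccccc2)c(C=O)c1OCc1ccccc1 | intermediate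
6 | 4-hydroxy-6-methyl-2H-pyran-2-one | CC1=CC(O)=CC(=O)O1 | starting material
7 | 4-hydroxy-6-methyl-3-[(phenylsulfanyl)methyl]-2H-pyran-2-one | CC1=CC(O)=C(CSc2ccccc2)C(=O)O1 | intermediate
8 | 4-hydroxy-3,6-dimethyl-2H-pyran-2-one | CC1=CC(O)=C(C)C(=O)O1 | intermediate
9 | 4-methoxy-3,6-dimethyl-2H-pyran-2-one | CC1=CC(OC)=C(C)C(=O)O1 | intermediate
10 | 6,6'-[[2,4,6-tris(benzyloxy)-5-bromo-1,3-phenylene]di[(E)-ethene-2,1-diyl]]bis(4-methoxy-3-methyl-2H-pyran-2-one) | Brc1c(OCc2ccccc2)c(/C=C/C2=CC(OC)=C(C)C(=O)O2)c(OCc2ccccc2)c(/C=C/C2=CC(OC)=C(C)C(=O)O2)c1OCc1ccccc1 | intermediate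
11 | 6,6'-[[2,4,6-tris(benzyloxy)-5-bromo-1,3-phenylene]di(ethane-2,1-diyl)]bis(4-methoxy-3-methyl-2H-pyran-2-one) | Brc1c(OCc2ccccc2)c(CCC2=CC(OC)=C(C)C(=O)O2)c(OCc2ccccc2)c(CCC2=CC(OC)=C(C)C(=O)O2)c1OCc1ccccc1 | intermediate
12 | dimethyl (2E,2'E)-7,7'-[2,4,6-tris(benzyloxy)-5-bromo-1,3-phenylene]bis(3-methoxy-2-methyl-5-oxohept-2-enoate) | Brc1c(OCc2ccccc2)c(CCC(=O)C/C(OC)=C(/C)C(=O)OC)c(OCc2ccccc2)c(CCC(=O)C/C(OC)=C(/C)C(=O)OC)c1OCc1ccccc1 | intermediate
13 | 2,2'-[[2,4,6-tris(benzyloxy)-5-bromo-1,3-phenylene]bis(methylene)]bis(5-methoxy-4-methylbenzene-1,3-diol) | Brc1c(OCc2ccccc2)c(Cc2c(O)cc(OC)c(C)c2O)c(OCc2ccccc2)c(Cc2c(O)cc(OC)c(C)c2O)c1OCc1ccccc1 | intermediate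
14 | 1,3,5-tris(benzyloxy)-2,4-bis[[2,6-bis(benzyloxy)-4-methoxy-3-methylphenyl]methyl]-6-bromobenzene | Brc1c(OCc2ccccc2)c(Cc2c(OCc3ccccc3)cc(OC)c(C)c2OCc2ccccc2)c(OCc2ccccc2)c(Cc2c(OCc3ccccc3)cc(OC)c(C)c2OCc2ccccc2)c1OCc1ccccc1 | intermediate
15 | (S)-2-methylbutanoic acid | CC[C@H](C)C(=O)O | starting material
16 | (2S)-1-(1H-imidazol-1-yl)-2-methylbutan-1-one | CC[C@H](C)C(=O)n1ccnc1 | intermediate
17 | (2S)-N-methoxy-N,2-dimethylbutanamide | CC[C@H](C)C(=O)N(C)OC | intermediate
18 | [2,4,6-tris(benzyloxy)-3,5-bis[[2,6-bis(benzyloxy)-4-methoxy-3-methylphenyl]methyl]phenyl]lithium | [Li]c1c(OCc2ccccc2)c(Cc2c(OCc3ccccc3)cc(OC)c(C)c2OCc2ccccc2)c(OCc2ccccc2)c(Cc2c(OCc3ccccc3)cc(OC)c(C)c2OCc2ccccc2)c1OCc1ccccc1 | intermediate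
19 | lithium (2S)-1-aryl-1-[methoxy(methyl)amino]-2-methylbutan-1-olate (aryl as in 18; carbinol carbon of undefined configuration) | CC[C@H](C)C(O[Li])(N(C)OC)c1c(OCc2ccccc2)c(Cc2c(OCc3ccccc3)cc(OC)c(C)c2OCc2ccccc2)c(OCc2ccccc2)c(Cc2c(OCc3ccccc3)cc(OC)c(C)c2OCc2ccccc2)c1OCc1ccccc1 | intermediate
20 | (2S)-1-[2,4,6-tris(benzyloxy)-3,5-bis[[2,6-bis(benzyloxy)-4-methoxy-3-methylphenyl]methyl]phenyl]-2-methylbutan-1-one | CC[C@H](C)C(=O)c1c(OCc2ccccc2)c(Cc2c(OCc3ccccc3)cc(OC)c(C)c2OCc2ccccc2)c(OCc2ccccc2)c(Cc2c(OCc3ccccc3)cc(OC)c(C)c2OCc2ccccc2)c1OCc1ccccc1 | intermediate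
21 | butanoic anhydride | CCCC(=O)OC(=O)CCC | starting material
22 | (2S)-1-[2,4,6-tris(benzyloxy)-3,5-bis[[2,6-bis(benzyloxy)-3-butanoyl-4-methoxy-5-methylphenyl]methyl]phenyl]-2-methylbutan-1-one | CC[C@H](C)C(=O)c1c(OCc2ccccc2)c(Cc2c(OCc3ccccc3)c(C(=O)CCC)c(OC)c(C)c2OCc2ccccc2)c(OCc2ccccc2)c(Cc2c(OCc3ccccc3)c(C(=O)CCC)c(OC)c(C)c2OCc2ccccc2)c1OCc1ccccc1 | intermediate
23 | agrimol B, (2S)-1-[3,5-bis[(3-butanoyl-2,6-dihydroxy-4-methoxy-5-methylphenyl)methyl]-2,4,6-trihydroxyphenyl]-2-methylbutan-1-one | CCCC(=O)c1c(O)c(Cc2c(O)c(Cc3c(O)c(C)c(OC)c(C(=O)CCC)c3O)c(O)c(C(=O)[C@@H](C)CC)c2O)c(O)c(C)c1OC | target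

**Count**

Total steps: 14. Longest linear sequence: 10 steps (steps 1, 2, 3, 7, 8, 9, 10, 12, 13, 14 from phloroglucinol; equally steps 4, 5, 6, 7, 8, 9, 10, 12, 13, 14 from the pyranone).

**Steps most likely to fail**

Step 9. The twofold ring transformation may stall after one arm. The opened keto ester may fragment by a vinylogous retro-Claisen cleavage before the slower closure at a secondary carbon. Benzyl groups or the bromine may be lost under methoxide at 185 °C. The fallback sets out from 9 and 5 and comes back at 13. Pyranone 9 alone, the direct 3-methyl homologue of the known substrate, is heated with NaOMe in methanol at 185 °C; closure from its C6 methyl group should give 5-methoxy-4-methylbenzene-1,3-diol F1. Dialdehyde 5 is reduced with NaBH4 in THF/MeOH to [2,4,6-tris(benzyloxy)-5-bromo-1,3-phenylene]dimethanol F2. This doubly activated benzylic diol then alkylates an excess of F1 twice under TsOH catalysis in CH2Cl2 (Friedel–Crafts benzylation) to give 13. The price is that the two free carbons of F1 are not differentiated, so the isomer linked between the two hydroxyls would have to be separated from its regioisomers.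

Step 12. Proton transfer to the hindered aryllithium (from the amide α-CH, from the N–OMe group with loss of formaldehyde, or from benzylic positions on warming) may outrun addition and lead to protodebromination. The fallback sets out from 14 and comes back at 23, with the stereocentre entering in the last operation. Bromide 14 is acylated on both outer rings with butanoic anhydride 21 and (CF3CO)2O as in step 13, which should give 2,4-bis[[2,6-bis(benzyloxy)-3-butanoyl-4-methoxy-5-methylphenyl]methyl]-1,3,5-tris(benzyloxy)-6-bromobenzene F3. Hydrogenolysis over Pd/C with Et3N then removes the seven benzyl groups and the bromine, giving 1,1'-[(2,4,6-trihydroxy-1,3-phenylene)bis[methylene(2,4-dihydroxy-6-methoxy-5-methyl-3,1-phenylene)]]bis(butan-1-one) F4. Acid 15 is converted with oxalyl chloride and catalytic DMF into (2S)-2-methylbutanoyl chloride F5. Friedel–Crafts acylation of F4 with F5 and TiCl4 in CH2Cl2 at the single free ring carbon, the classical closing move for acylphloroglucinols, should then give 23.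

Step 7. The second condensation may stall at an aldehyde flanked by two benzyloxy groups, and prolonged heating with methoxide may erode the pyranone by retro-aldol reaction or ring opening. The fallback sets out from 9 and comes back at 10. Pyranone 9 is deprotonated at its C6 methyl group with LiN(SiMe3)2 (2 equiv, THF, −78 °C) and quenched with diethyl chlorophosphate to give diethyl [(4-methoxy-3-methyl-2-oxo-2H-pyran-6-yl)methyl]phosphonate F6. Horner–Wadsworth–Emmons olefination of dialdehyde 5 with F6 (NaH, THF, 0 °C to rt) is irreversible and should give the (E,E)-bis(styrylpyranone) 10.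

**Further compounds**

F1 | step 9 | 5-methoxy-4-methylbenzene-1,3-diol | Cc1c(O)cc(O)cc1OC
F2 | step 9 | [2,4,6-tris(benzyloxy)-5-bromo-1,3-phenylene]dimethanol | OCc1c(OCc2ccccc2)c(Br)c(OCc2ccccc2)c(CO)c1OCc1ccccc1
F3 | step 12 | 2,4-bis[[2,6-bis(benzyloxy)-3-butanoyl-4-methoxy-5-methylphenyl]methyl]-1,3,5-tris(benzyloxy)-6-bromobenzene | Brc1c(OCc2ccccc2)c(Cc2c(OCc3ccccc3)c(C(=O)CCC)c(OC)c(C)c2OCc2ccccc2)c(OCc2ccccc2)c(Cc2c(OCc3ccccc3)c(C(=O)CCC)c(OC)c(C)c2OCc2ccccc2)c1OCc1ccccc1
F4 | step 12 | 1,1'-[(2,4,6-trihydroxy-1,3-phenylene)bis[methylene(2,4-dihydroxy-6-methoxy-5-methyl-3,1-phenylene)]]bis(butan-1-one) | CCCC(=O)c1c(O)c(Cc2c(O)c(Cc3c(O)c(C)c(OC)c(C(=O)CCC)c3O)c(O)cc2O)c(O)c(C)c1OC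
F5 | step 12 | (2S)-2-methylbutanoyl chloride | CC[C@H](C)C(=O)Cl
F6 | step 7 | diethyl [(4-methoxy-3-methyl-2-oxo-2H-pyran-6-yl)methyl]phosphonate | CCOP(=O)(OCC)CC1=CC(OC)=C(C)C(=O)O1
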